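**Plan**
- Retrosynthesis: the enone C=C bond is cut first (aldol condensation), giving 4-hydroxybenzaldehyde and an 8-acetylchroman-3-ol. The C3–OH is traced back to a C3–B bond. The pyran ring is then cut at C4–C3 and O1–C2 together (retro oxa-[4+2]) to an ortho-quinone methide of ring A and an isobutenylboronate. Last, the benzylic carbon C4 is cut from ring A, leading to paeonol and formaldehyde.
- Forward: ring A is bought (paeonol). C4 is attached ortho to the phenol through a boron template, the pyran ring is closed in the key cycloaddition, C–B is oxidised to C–OH, and the cinnamoyl chain is joined last by Claisen–Schmidt condensation.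
- Enabling feature: O1 on C8a and the benzylic C4 on C4a are ortho on ring A, so O1=C8a–C4a=C4 is a latent ortho-quinone methide. The C8 acetyl carbonyl next to O1 gives a second oxygen for two-point binding of a chiral Lewis acid. The gem-dimethyl group at C2 polarises the 2π partner so that C4 bonds to C3 and O1 to C2.
- Stereochemistry: the only stereocentre (C3, S) is set in the key step by the chiral scandium catalyst as a C–B bond and is passed on with retention in the oxidation. The E alkene results from thermodynamic control in the condensation.

Key step: step 3

Remark: paraformaldehyde is drawn as its monomer; the sense of induction in step 3 rests on a working model only, so the ligand enantiomer that leads to the 3S adduct would be assigned by a test reaction.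

**Step 1**
Reactants: 1 1-(2-hydroxy-4-methoxyphenyl)ethan-1-one (paeonol); 2 phenylboronic acid; 3 paraformaldehyde
Product: 4 1-(5-methoxy-2-phenyl-4H-1,3,2-benzodioxaborinin-8-yl)ethan-1-one (cyclic phenylboronate of the ortho-hydroxymethyl phenol)
Conditions: PhB(OH)2 (1.2 equiv), (CH2O)n (4 equiv), EtCO2H (0.3 equiv), toluene, reflux, Dean–Stark trap
Reagents that add atoms: none
Why: Boron-templated ortho-hydroxymethylation of a phenol: phenylboronic acid tethers the phenolic oxygen and formaldehyde so that the C–C bond can form only at the free ortho carbon (activated by the ortho OH and the ortho OMe), and the diol is trapped as its cyclic boronate, which stops further reaction with formaldehyde; no stereocentre is formed.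

**Step 2**
Reactants: 4 1-(5-methoxy-2-phenyl-4H-1,3,2-benzodioxaborinin-8-yl)ethan-1-one
Product: 5 1-[2-hydroxy-3-(hydroxymethyl)-4-methoxyphenyl]ethan-1-one
Conditions: 30% aq. H2O2 (3 equiv), THF, 0 °C to rt; product kept cold and used promptly
Reagents that add atoms: none
Why: Oxidation of the B–phenyl bond by hydrogen peroxide followed by hydrolysis of the borate frees the phenol and the benzylic alcohol irreversibly under near-neutral conditions that should leave the aryl ketone untouched; no stereocentre is formed.

**Step 3**
Reactants: 5 1-[2-hydroxy-3-(hydroxymethyl)-4-methoxyphenyl]ethan-1-one; 6 4,4,5,5-tetramethyl-2-(2-methylprop-1-en-1-yl)-1,3,2-dioxaborolane (isobutenylboronic acid pinacol ester)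
Product: 8 1-[(3S)-5-methoxy-2,2-dimethyl-3-(4,4,5,5-tetramethyl-1,3,2-dioxaborolan-2-yl)-3,4-dihydro-2H-chromen-8-yl]ethan-1-one, via acyl ortho-quinone methide 7 (not isolated)
Conditions: Sc(OTf)3 (10 mol %), 2,6-bis(4-phenyl-4,5-dihydro-1,3-oxazol-2-yl)pyridine (12 mol %, single enantiomer chosen for (3S)-8), 4 Å molecular sieves, 6 (3 equiv), CH2Cl2, −20 °C, slow addition of 5
Reagents that add atoms: none
Why: Proposed new method: Sc(OTf)3 carrying the tridentate pybox ligand should bind 5 at the phenolic O and the neighbouring acetyl O, ionise the benzylic C–OH (doubly stabilised by the ortho O and the ortho OMe; water is the only by-product) and so release the acyl ortho-quinone methide 7 as a rigid six-membered chelate inside the chiral pocket, where its O=C–C=CH2 heterodiene adds the C=C bond of 6 in an inverse-electron-demand oxa-[4+2] cycloaddition. The closest known reaction types are the acid-catalysed hetero-Diels–Alder reactions of ortho-quinone methides generated in situ from ortho-hydroxybenzyl alcohols with styrenes and alkyl-substituted alkenes, and the enantioselective hetero-Diels–Alder reactions of two-point-binding enones on chiral oxazoline-ligated Lewis acids; an alkenylboronic ester has not been shown as the 2π partner, nor the ring acyl group as the second binding point. The pyran ring closes by a suprafacial [4π+2π] cycloaddition that is concerted but asynchronous, with C4–C3 bond formation leading and O1–C2 bond formation following (at the stepwise limit, a six-membered closure of the scandium phenoxide oxygen on the tertiary cation). The single new stereocentre, the boron-bearing C3, is defined by which face of the alkene meets the methide CH2, and this is controlled by the twofold-symmetric ligand, which screens one face of the planar chelated quinone methide, together with the exo placement of the bulky pinacol boronate. Regioselectivity (CH2 to the boron-bearing CH, O to CMe2) is secured by positive charge building up on the carbon that carries two methyl groups and lies β to the electron-releasing C–B bond, and chemoselectivity over alkenyl transfer from boron is secured by the weakly Lewis acidic pinacol ester and by the quinone oxygen being occupied by scandium. Slow addition of 5 to an excess of 6 over molecular sieves is needed to suppress self-condensation of 7 and hydrolysis of the boronate.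

**Step 4**
Reactants: 8 1-[(3S)-5-methoxy-2,2-dimethyl-3-(4,4,5,5-tetramethyl-1,3,2-dioxaborolan-2-yl)-3,4-dihydro-2H-chromen-8-yl]ethan-1-one
Product: 9 1-[(3S)-3-hydroxy-5-methoxy-2,2-dimethyl-3,4-dihydro-2H-chromen-8-yl]ethan-1-one
Conditions: NaBO3·4H2O (4 equiv), THF/H2O 1:1, rt
Reagents that add atoms: sodium perborate tetrahydrate, [Na+].[Na+].O[B-]1(O)OO[B-](O)(O)OO1
Why: Oxidation of a secondary alkylboronic ester (the oxidative work-up of hydroboration): the peroxide adds to boron and C3 migrates from boron to oxygen with retention, so the 3S configuration should be carried over unchanged; perborate is mild enough to spare the aryl ketone, and, as in hydroboration–oxidation of 2H-chromenes, oxidation is expected to outrun β-elimination of the aryloxy group.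

**Step 5**
Reactants: 9 1-[(3S)-3-hydroxy-5-methoxy-2,2-dimethyl-3,4-dihydro-2H-chromen-8-yl]ethan-1-one; 10 4-hydroxybenzaldehyde
Product: 11 (E)-1-[(3S)-3-hydroxy-5-methoxy-2,2-dimethyl-3,4-dihydro-2H-chromen-8-yl]-3-(4-hydroxyphenyl)prop-2-en-1-one
Conditions: KOH (50% aq., 5 equiv), EtOH, rt to 50 °C; then 1 M HCl to pH 5
Reagents that add atoms: none
Why: Claisen–Schmidt aldol condensation: the methyl ketone enolate adds to the non-enolisable aldehyde and E1cB dehydration should give the conjugated E enone under thermodynamic control, while the C3 stereocentre, remote from any acidic position, is not touched.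

**Compound list**
1 | 1-(2-hydroxy-4-methoxyphenyl)ethan-1-one (paeonol) | CC(=O)c1ccc(OC)cc1O | starting material
2 | phenylboronic acid | OB(O)c1ccccc1 | starting material
3 | paraformaldehyde (formaldehyde unit) | C=O | starting material
4 | 1-(5-methoxy-2-phenyl-4H-1,3,2-benzodioxaborinin-8-yl)ethan-1-one | CC(=O)c1ccc(OC)c2COB(c3ccccc3)Oc12 | intermediate
5 | 1-[2-hydroxy-3-(hydroxymethyl)-4-methoxyphenyl]ethan-1-one | CC(=O)c1ccc(OC)c(CO)c1O | intermediate
6 | 4,4,5,5-tetramethyl-2-(2-methylprop-1-en-1-yl)-1,3,2-dioxaborolane | CC(C)=CB1OC(C)(C)C(C)(C)O1 | starting material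
7 | 2-acetyl-5-methoxy-6-methylidenecyclohexa-2,4-dien-1-one (scandium-bound, not isolated) | CC(=O)C1=CC=C(OC)C(=C)C1=O | intermediate
8 | 1-[(3S)-5-methoxy-2,2-dimethyl-3-(4,4,5,5-tetramethyl-1,3,2-dioxaborolan-2-yl)-3,4-dihydro-2H-chromen-8-yl]ethan-1-one | COc1ccc(C(C)=O)c2c1C[C@H](B3OC(C)(C)C(C)(C)O3)C(C)(C)O2 | intermediate
9 | 1-[(3S)-3-hydroxy-5-methoxy-2,2-dimethyl-3,4-dihydro-2H-chromen-8-yl]ethan-1-one | COc1ccc(C(C)=O)c2c1C[C@H](O)C(C)(C)O2 | intermediate
10 | 4-hydroxybenzaldehyde | O=Cc1ccc(O)cc1 | starting material
11 | (E)-1-[(3S)-3-hydroxy-5-methoxy-2,2-dimethyl-3,4-dihydro-2H-chromen-8-yl]-3-(4-hydroxyphenyl)prop-2-en-1-one | COc1ccc(C(=O)/C=C/c2ccc(O)cc2)c2c1C[C@H](O)C(C)(C)O2 | target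

**Step count**
Total steps: 5. Longest linear sequence: 5 steps (1 to 4 to 5 to 8 to 9 to 11).

**Steps most likely to fail**

Step 3 (proposed new method). Several processes could defeat it:
- poor enantioface discrimination, if a proton-catalysed background reaction runs outside the chiral pocket;
- transfer of the alkenyl group from boron with loss of boron instead of ring closure;
- Lewis-acid-induced β-elimination of the newly formed boryl ether;
- self-condensation of the quinone methide.

The fallback uses known chemistry, sets out from 1 and comes back at 9. Paeonol 1 would be condensed with 3-methylbut-2-enal under the same boron template (PhB(OH)2, EtCO2H, toluene, reflux). Ortho-alkylation, dehydration and oxa-6π electrocyclisation should give 1-(5-methoxy-2,2-dimethyl-2H-chromen-8-yl)ethan-1-one F1. Jacobsen–Katsuki epoxidation would follow, using the (S,S)-salen complex [N,N'-bis(3,5-di-tert-butylsalicylidene)-1,2-cyclohexanediamine]MnCl (trivalent manganese), NaOCl and 4-phenylpyridine N-oxide in CH2Cl2 at 0 °C. By analogy with other 2,2-dimethylchromenes this is expected to give 1-[(3S,4S)-3,4-epoxy-5-methoxy-2,2-dimethyl-3,4-dihydro-2H-chromen-8-yl]ethan-1-one F2. Hydrogenolysis of the benzylic C4–O bond only (H2, 1 atm, Pd/C, EtOAc, rt, stopped at consumption of the epoxide) would then give 9 with C3 untouched.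

Step 1. The hydrogen-bonded, acyl-deactivated phenol may fail to enter the boron template, so that no C–C bond forms, or it may react further with formaldehyde. The fallback sets out from 1 and comes back at 5. Magnesium-mediated ortho-formylation (MgCl2, Et3N, paraformaldehyde, MeCN, reflux) goes through the more nucleophilic magnesium phenoxide and should give 3-acetyl-2-hydroxy-6-methoxybenzaldehyde F3. Chemoselective reduction of the aldehyde in the presence of the ketone (NaBH(OAc)3, THF, rt) would then give 5.

Step 5. Aldol addition may be sluggish because the aldehyde is present as its poorly electrophilic phenoxide, giving incomplete conversion and loss of aldehyde by disproportionation on forcing. The fallback sets out from 9 and comes back at 11. Commercial 4-(methoxymethoxy)benzaldehyde would be condensed with 9 (KOH, EtOH, rt) to give (E)-1-[(3S)-3-hydroxy-5-methoxy-2,2-dimethyl-3,4-dihydro-2H-chromen-8-yl]-3-[4-(methoxymethoxy)phenyl]prop-2-en-1-one F4. The acetal would then be removed (3 M HCl, MeOH, 50 °C) to give 11.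

**Further compounds**
F1 | step 3 | 1-(5-methoxy-2,2-dimethyl-2H-chromen-8-yl)ethan-1-one | CC(=O)c1ccc(OC)c2C=CC(C)(C)Oc12
F2 | step 3 | 1-[(3S,4S)-3,4-epoxy-5-methoxy-2,2-dimethyl-3,4-dihydro-2H-chromen-8-yl]ethan-1-one | COc1ccc(C(C)=O)c2c1[C@@H]1O[C@@H]1C(C)(C)O2
F3 | step 1 | 3-acetyl-2-hydroxy-6-methoxybenzaldehyde | CC(=O)c1ccc(OC)c(C=O)c1O
F4 | step 5 | (E)-1-[(3S)-3-hydroxy-5-methoxy-2,2-dimethyl-3,4-dihydro-2H-chromen-8-yl]-3-[4-(methoxymethoxy)phenyl]prop-2-en-1-one | COc1ccc(C(=O)/C=C/c2ccc(OCOC)cc2)c2c1C[C@H](O)C(C)(C)O2
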